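Before any numbers I had in mind a neighbour of this flask, the same charge stopped at 40 h, and the question of how so little initiator gets the monomer moving at all.

    free monomer + initiator → living end + monomer in chains (k1 = 0.010 M⁻¹ h⁻¹)
    free monomer + living end → monomer in chains + living end, rate k2*[living end]*[free monomer] (k2 = 2.3 M⁻¹ h⁻¹)
    crystals ⇌ monomer in chains, rate k3*(cs3 - [monomer in chains]) while solid is left; crystals form when [monomer in chains] > cs3 (cs3 = 0.18 M, k3 = 0.51 h⁻¹)

free monomer 0.40 M; initiator 1.9 mol%; time 4.0 d

- amount of monomer in chains and crystals together at 4.0 d, in percent of the free monomer charged
- concentration of monomer in chains in solution at 10 h, in percent of saturation
- the change that raises the amount of monomer in chains and crystals together at 4.0 d, in percent of the free monomer charged most ("none" if none brings more than 2 percentage points) (violet / grey / green / none)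
- amount of monomer in chains and crystals together at 4.0 d, in percent of the free monomer charged, after grey

- violet: doubling the dissolution coefficient of step 3, all else as stated
- grey: doubling the amount of initiator, all else as stated
- green: doubling the solubility in step 3, all else as stated

- amounts and yields of monomer in chains count crystals too
- given per volume of solution although it is solid: crystals
- run time (flask): 4.0 d

I began with two extremes. If the whole initiator charge, 0.00760 M, became living ends at the outset, free monomer would fall pseudo-first-order and y would reach 81.3 %. If no living end ever added monomer, the first step by itself, with the initiator running down and c(free monomer) held at its start, would give 0.606 %. The real flask lies between them, and where depends on how fast ends are born. The initiator's lifetime at the starting c(free monomer) is 250 h, longer than the run, so I let c(living end) climb in a straight line at the starting rate. The second step then leaves a fraction of free monomer equal to the exponential of minus (t/τ) squared over two. Here τ is the lag, 120 h, the reciprocal square root of the two rate constants times both charges: the crossing at which the ends born so far, working that long, use one lifetime of free monomer.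

The flask's 4.0 d is shorter than τ. With the first step's share added, I got y of 28.3 %, a ceiling, since I held the birth rate at its start. The same sum at 10 h gave sat of 0.946 %. Grey shortens τ to 84.9 h, with a ceiling of 49.0 %. The third step moves material between two forms that y counts together, and crystals stand on the left of neither other step, so I expected nothing from violet or green.

The forecast gave y of 24.3 %, lower than my ceiling, sat of 0.93 %, grey as best with 41.6 %, and said “violet and green leave y unchanged”.

The flask gave y of 24.4 % and sat of 0.930 %; grey was best, gaining 17 percentage points to reach 41.6 %, against 0 points for violet and 0 points for green. At 4.00 d the flask's initiator still had a half-life of 9.5 d by the first step, longer than the run, with 71 % of it left, while the second step used free monomer 96 times as fast as the first. The flask thus ended at t/τ of 0.800, and the neighbour, at t/τ of 0.333, where the ramp's ceiling was 5.74 %, gave 5.39 %.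

(All constants are assumed, and the outcome is calculated.)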